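Slowness helps here: at low conversion the two hands of substrate compete for one partner, so reckon with the ratio of their rates and let what they share cancel.

| flask | left-handed substrate | right-handed substrate | gas | racemization catalyst | temperature | remark | time |
|---|---|---|---|---|---|---|---|
| theta | 8 mM | 8 mM | 0.79 mM (held) | 1.4 mM | −20 °C | run made earlier |  |
| delta | 32 mM | 32 mM | 0.79 mM (held) | 1.4 mM | 13 °C | run made earlier |  |
| ash | 16 mM | 16 mM | 0.79 mM (held) | 1.4 mM | −35 °C |  | 25 h |
| oak | 16 mM | 16 mM | 0.79 mM (held) | 1.4 mM | −5 °C |  | 25 h |
| maple | 16 mM | 16 mM | 0.79 mM (held) | 1.4 mM | 25 °C |  | 25 h |

theta run (percent of the left-handed substrate and right-handed substrate together charged)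

| time / h | left-handed product / % | right-handed product / % |
|---|---|---|
| 1.33 | 0.5 | 0 |
| 4.00 | 1.6 | 0.5 |
| 6.00 | 2.9 | 0.3 |
| 10.0 | 4.7 | 0.1 |

delta run (percent of the left-handed substrate and right-handed substrate together charged)

| time / min | left-handed product / % | right-handed product / % |
|---|---|---|
| 15.0 | 0 | 0.3 |
| 40.0 | 1.4 | 0.4 |
| 60.0 | 2.2 | 0.1 |
| 120 | 3.9 | 2.3 |

(standard deviation of a reading: 0.3 percentage points)

- partner is single-handed; left-handed substrate and right-handed substrate are mirror images of each other, charged as a racemate, each of them at the stated concentration
- at the start none of partner is dissolved
- what was read earlier has a scatter of 0.3 percentage points, one standard deviation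
- on the list of suspects stand: left-handed substrate + racemization catalyst <-> right-handed substrate + racemization catalyst; gas <-> partner; partner + right-handed substrate -> right-handed product; partner -> decomposed reagent; partner + left-handed substrate -> left-handed product
- an excess is the difference of the two amounts in percent of their sum
- an excess is below zero if the other one leads
- the handed part of partner does not stay in what it makes, so the products of the two hands are mirror images too

- the flask with the highest excess of left-handed product over right-handed product ("all alike" if they lie within 1.5 percentage points) (ash / oak / maple / all alike)
- excess of left-handed product over right-handed product at the end, ash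
- excess of left-handed product over right-handed product at the end, oak
- excess of left-handed product over right-handed product at the end, maple

Try each given number in turn. Shift the gas level and partner shifts, but partner multiplies both product rates, so their ratio stays and a rough value will do, whether or not dissolving is fast. Shift the common substrate charge and both hands scale alike, so that number matters little too. The racemization catalyst evens out a gap between the substrates, and while they stand nearly equal there is little gap, though the readings don't give its rate. What must be known well is the selectivity factor, the ratio of the left-handed to the right-handed rate constant. With equal substrates the excess is that factor less one, over the factor plus one. Going from 20 to 40 moves the excess from 90.5% to 95.1%, but going from 2 to 4 moves it from 33.3% to 60.0%, so small factors need the care.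

Now add up the columns. The theta readings give a selectivity factor of 10.8 at −20 °C, but their right-handed sum of 0.900% carries a scatter of 0.6 percentage points. The delta readings give 2.42 at 13 °C. The logarithm of the factor against inverse temperature then has a slope of 3280 K. That gives factors of 24.4 for ash, 5.22 for oak and 1.53 for maple. My excesses are 92.1%, 67.8% and 20.9%. Read oak and maple as high, since left-handed substrate is used faster than right-handed substrate and falls behind there.

The forecast, which says “so I shade the values slightly”, names ash and gives 94%, 68% and 7% for ash, oak and maple; for maple it stands lower than my reckoning.

The flasks give ash as highest, with 91.3% for ash, 61.6% for oak and 12.6% for maple.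

    left-handed substrate + racemization catalyst ⇌ right-handed substrate + racemization catalyst, rate k1*[racemization catalyst]*[left-handed substrate] forward; the back reaction follows from the equilibrium constant (k = 25.2 L mol⁻¹ h⁻¹, Ea = 61.0 kJ mol⁻¹)
    gas ⇌ partner, rate k2*(csat - [partner]) (kL = 4.18 h⁻¹)
    partner + right-handed substrate → right-handed product (k = 177 L mol⁻¹ h⁻¹, Ea = 69.0 kJ mol⁻¹)
    partner → decomposed reagent (k = 0.00628 h⁻¹, Ea = 99.0 kJ mol⁻¹)
    partner + left-handed substrate → left-handed product (k = 317 L mol⁻¹ h⁻¹, Ea = 44.0 kJ mol⁻¹)
    (constants at 25 °C)

In ash at 25.0 h, partner goes to left-handed product 21 times as fast as to right-handed product, with 46.6% of left-handed and 49.8% of right-handed substrate standing. At that time in ash, the step to left-handed product takes left-handed substrate 39 times as fast as forward racemization does.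

Run the ash recipe instead at −20 °C, the temperature of theta: the factor 10.8 read there gives 83.1%. That flask gives 81.2%, with 78% of its left-handed substrate left.

(The numbers in the tables stem from a simulated flask with constants of no real substance, and the scatter is random.)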